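The route rests on cutting, not forming, a bond: the C1 ketone and the C6 lactone carbinol lie 1,6 across the ten-membered ring, so the ring is the periphery of a bicyclo[4.4.0]dec-1(6)-ene (rings A and B) whose shared C1=C6 alkene is cleaved by ozone. In one operation the rigid octalin 28, which already holds the C3 silyl ether, the C4–C5 epoxide, the C8 ester, C10 and a C7=C11 ester of fixed geometry, becomes cyclodecane-1,6-dione 31. The C7=C11 geometry comes from a furan that is opened oxidatively; C6 reduction then closes the butenolide.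

Key step: step 19

Remark: atoms carry germacrane labels (C1 ketone, C3 carbinol, C4–C5 epoxide, C6 lactone carbinol, C7=C11, C8 acyloxy carbon, C10 CHMe, C12 ester or lactone carbonyl, C13 acetoxymethyl); ring A = C1–C6, ring B = C1, C6–C10.
Assumption: the cinchona catalyst of step 1 is the pseudoenantiomer that gives the S half-ester, and hydride enters C8 in step 11 anti to the C10 methyl group, so that the inverting esterification of step 16 is the right one (a trans alcohol would be esterified with retention instead).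

Step 1
Reactants: 1 3-methylglutaric anhydride
Product: 2 (S)-5-methoxy-3-methyl-5-oxopentanoic acid
Conditions: MeOH, (DHQ)2AQN or (DHQD)2AQN (pseudoenantiomer giving the S acid), Et2O, −40 °C
Reagents that add atoms: methanol, CO
Why: Organocatalytic desymmetrising alcoholysis of a prochiral cyclic anhydride, in which the cinchona amine activates methanol and differentiates the enantiotopic carbonyl groups, sets the C10 stereocentre (S).

Step 2
Reactants: 2 (S)-5-methoxy-3-methyl-5-oxopentanoic acid
Product: 4 dimethyl (5S)-5-methyl-3-oxoheptanedioate, via acyl imidazolide 3 (not isolated)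
Conditions: CDI, THF, rt; then KO2CCH2CO2Me, MgCl2, Et3N, MeCN, rt; aq. HCl
Reagents that add atoms: potassium methyl malonate, COC(=O)CC(=O)[O-].[K+]
Why: Masamune–Brooks homologation, in which the imidazolide acylates the magnesium malonate and decarboxylation gives the β-keto ester, leaves the remote methyl ester and the non-enolisable C10 centre untouched.

Step 3
Reactants: 4 dimethyl (5S)-5-methyl-3-oxoheptanedioate; 5 methyl bromopyruvate
Product: 7 dimethyl 2-[(2S)-4-methoxy-2-methyl-4-oxobutyl]furan-3,4-dicarboxylate, via hydroxydihydrofuran 6 (not isolated)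
Conditions: pyridine, THF, 0 °C to rt; then TsOH·H2O (cat.), toluene, 60 °C
Reagents that add atoms: none
Why: Feist–Benary furan synthesis, in which the C7 methylene adds to the pyruvate ketone, the C8 enol oxygen displaces bromide and acid dehydration aromatises, locks C13 cis to the C8 oxygen and the C12 ester cis to C6 across the future C7=C11 bond.

Step 4
Reactants: 7 dimethyl 2-[(2S)-4-methoxy-2-methyl-4-oxobutyl]furan-3,4-dicarboxylate
Product: 8 dimethyl (6S)-6-methyl-4-oxo-4,5,6,7-tetrahydro-1-benzofuran-3,5-dicarboxylate (epimers at the ester-bearing carbon)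
Conditions: NaOMe, MeOH/THF, 60 °C; aq. HCl
Reagents that add atoms: none
Why: Dieckmann condensation, in which the aliphatic ester enolate (C1) attacks the adjacent furan ester (C6) in a six-membered closure of ring B driven by deprotonation of the β-keto ester, is favoured over attack on the other furan ester, which would need a seven-membered ring.

Step 5
Reactants: 8 dimethyl (6S)-6-methyl-4-oxo-4,5,6,7-tetrahydro-1-benzofuran-3,5-dicarboxylate; 9 2-bromo-N-methoxy-N-methylacetamide
Product: 10 C1-alkylated β-keto ester (C1 quaternary; configuration there not defined)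
Conditions: K2CO3, NaI (cat.), acetone, 50 °C
Reagents that add atoms: none
Why: SN2 C-alkylation of the soft β-keto ester enolate by an α-bromo amide brings in C2 and C3, and the configuration at C1 is irrelevant because C1 becomes sp2 in step 7.

Step 6
Reactants: 10 C1-alkylated β-keto ester
Product: 11 methyl (6S)-5-{2-[methoxy(methyl)amino]-2-oxoethyl}-6-methyl-4-oxo-4,5,6,7-tetrahydro-1-benzofuran-3-carboxylate (C1 epimers)
Conditions: LiCl, H2O, DMSO, 140 °C
Reagents that add atoms: none
Why: Krapcho dealkoxycarbonylation, in which chloride demethylates the activated β-keto ester and the carboxylate loses CO2, spares the less electrophilic furoate ester and the Weinreb amide.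

Step 7
Reactants: 11 ketone Weinreb amide
Product: 12 enol triflate: methyl (6S)-5-{2-[methoxy(methyl)amino]-2-oxoethyl}-6-methyl-4-(trifluoromethanesulfonyloxy)-6,7-dihydro-1-benzofuran-3-carboxylate
Conditions: KN(SiMe3)2, THF, −78 °C; PhNTf2, −78 to 0 °C
Reagents that add atoms: N-phenylbis(trifluoromethanesulfonimide), O=S(=O)(N(c1ccccc1)S(=O)(=O)C(F)(F)F)C(F)(F)F
Why: Enolate O-sulfonylation is regiospecific because the C6 ketone can enolise only towards C1 (C7 is a furan carbon), so the C1=C6 double bond is fixed and kept electron-poor for step 11.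

Step 8
Reactants: 12 enol triflate
Product: 13 isopropenyl ketone: methyl (6S)-6-methyl-5-(3-methyl-2-oxobut-3-enyl)-4-(trifluoromethanesulfonyloxy)-6,7-dihydro-1-benzofuran-3-carboxylate
Conditions: CH2=C(CH3)MgBr (1.5 equiv), THF, −78 to −20 °C; aq. NH4Cl
Reagents that add atoms: isopropenylmagnesium bromide, CC(=C)[Mg]Br
Why: Weinreb ketone synthesis stops at the ketone through the magnesium-chelated tetrahedral adduct, and the amide reacts ahead of the hindered conjugated furoate ester while the enol triflate is inert to the Grignard reagent.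

Step 9
Reactants: 13 isopropenyl ketone
Product: 14 allylic alcohol: methyl (6S)-5-[(2S)-2-hydroxy-3-methylbut-3-enyl]-6-methyl-4-(trifluoromethanesulfonyloxy)-6,7-dihydro-1-benzofuran-3-carboxylate
Conditions: (R)-Me-CBS (0.2 equiv), catecholborane, toluene, −78 °C; MeOH
Reagents that add atoms: none
Why: Corey–Bakshi–Shibata reduction, with the isopropenyl group as the large and the C2 methylene as the small substituent, should give the 3S carbinol under catalyst control without hydroboration of the enone.

Step 10
Reactants: 14 allylic alcohol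
Product: 15 TBS ether of 14
Conditions: TBSOTf, 2,6-lutidine, CH2Cl2, −78 °C
Reagents that add atoms: tert-butyldimethylsilyl trifluoromethanesulfonate, CC(C)(C)[Si](C)(C)OS(=O)(=O)C(F)(F)F
Why: Silylation with a silyl triflate and a hindered base protects C3–OH as a bulky ether that later shields one face of C4=C5.

Step 11
Reactants: 15 TBS ether
Product: 18 diol enol triflate (8R-OH cis to 10-Me; C13H2OH cis to C8; CO2Me cis to C6), via furan endoperoxide 16 (not isolated), via Z-enedione 17 (not isolated)
Conditions: O2, hν, tetraphenylporphyrin (cat.), CH2Cl2, −78 °C; Me2S; then MeOH, CeCl3·7H2O, NaBH4, −78 °C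
Reagents that add atoms: oxygen, O=O
Why: Furan photooxygenation ([4+2] addition of singlet oxygen), sulfide reduction to the Z-enedione and Luche 1,2-reduction of both carbonyl groups unveil C8–OH and C13–OH with the ring-derived C7=C11 geometry, hydride being expected to enter C8 anti to the C10 methyl group (1,3-diaxial avoidance) to give the alcohol cis to that methyl, while the electron-poor enol triflate and the 1,1-disubstituted alkene do not compete for singlet oxygen.

Step 12
Reactants: 18 diol enol triflate
Product: 19 vinyl diene diol (C5 vinyl group on C6)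
Conditions: Bu3SnCH=CH2, Pd(PPh3)4 (5 mol %), LiCl, THF, 65 °C
Reagents that add atoms: tributyl(vinyl)stannane, C=C[Sn](CCCC)(CCCC)CCCC
Why: Stille cross-coupling (oxidative addition of the enol triflate to zerovalent palladium, chloride-assisted transmetalation, reductive elimination) attaches C5 to C6 and is run before any allylic ester is present.

Step 13
Reactants: 20 4-methylfuran-2(5H)-one
Product: 23 4-methoxybenzyl (Z)-4-acetoxy-3-methylbut-2-enoate, via sodium hydroxy-enoate 21 (not isolated), via hydroxy ester 22 (not isolated)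
Conditions: NaOH (1.0 equiv), H2O/THF, 0 °C, evaporate; PMBCl, DMF, rt; Ac2O, pyridine, DMAP, 0 °C
Reagents that add atoms: sodium hydroxide, [Na+].[OH-]; 4-methoxybenzyl chloride, COc1ccc(CCl)cc1; acetic anhydride, CC(=O)OC(C)=O
Why: Saponification opens the butenolide to the Z-hydroxy carboxylate whose geometry is inherited from the ring, SN2 O-alkylation of the carboxylate blocks the acid terminus, and acetylation caps the γ-hydroxyl before it can relactonise.

Step 14
Reactants: 23 4-methoxybenzyl (Z)-4-acetoxy-3-methylbut-2-enoate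
Product: 24 (Z)-4-acetoxy-3-methylbut-2-enoic acid
Conditions: CF3CO2H, anisole, CH2Cl2, 0 °C
Reagents that add atoms: none
Why: Acidolysis of the 4-methoxybenzyl ester (benzylic C–O ionisation, cation trapped by anisole) frees the acid without touching the primary allylic acetate.

Step 15
Reactants: 19 vinyl diene diol
Product: 25 C13 monoacetate (8R-OH free)
Conditions: AcCl (1.05 equiv), 2,4,6-collidine, CH2Cl2, −78 °C
Reagents that add atoms: acetyl chloride, CC(Cl)=O
Why: Kinetic acylation at low temperature selects the unhindered primary allylic C13–OH over the secondary C8–OH.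

Step 16
Reactants: 25 C13 monoacetate; 24 (Z)-4-acetoxy-3-methylbut-2-enoic acid
Product: 26 C8 ester (8S; acyloxy group trans to 10-Me)
Conditions: PPh3, DIAD, toluene, 0 °C to rt
Reagents that add atoms: none
Why: Mitsunobu esterification, in which the carboxylate displaces the C8 oxyphosphonium ion by SN2, attaches the side chain without activating the isomerisation-prone Z-acid and inverts C8 to the 8S configuration trans to the C10 methyl group.

Step 17
Reactants: 26 C8 ester
Product: 27 octalin diene (ring A closed; C4=C5 and C1=C6; 3S-OTBS)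
Conditions: second-generation Hoveyda–Grubbs catalyst RuCl2(H2IMes)(=CH–C6H4-2-OiPr) (5 mol %), 1,4-benzoquinone (10 mol %), CH2Cl2, 40 °C
Reagents that add atoms: none
Why: Ring-closing olefin metathesis between the C6 vinyl group and the isopropenyl group closes ring A at the trisubstituted C4=C5 bond with loss of ethylene, the tetrasubstituted and ester-conjugated alkenes being inert to the ruthenium carbene.

Step 18
Reactants: 27 octalin diene
Product: 28 epoxy octalin with C7 alkylidene ester (4,5-epoxide anti to 3-OTBS)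
Conditions: aq. NaOCl (pH 11.3), MnCl(salen) (5 mol %; salen = N,N'-bis(3,5-di-tert-butylsalicylidene)ethane-1,2-diamine dianion), 4-phenylpyridine N-oxide, CH2Cl2, 0 °C
Reagents that add atoms: sodium hypochlorite, [Na+].[O-]Cl
Why: Oxo-manganese(salen) epoxidation of a conjugated diene favours, through its side-on approach, the trisubstituted C4=C5 alkene over the tetrasubstituted C1=C6 and the enoate alkenes, and delivers oxygen anti to the C3 silyl ether, which allylic strain with the C4 methyl group holds pseudoaxial, so setting C4 and C5.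

Step 19
Reactants: 28 epoxy octalin with C7 alkylidene ester
Product: 31 cyclodecane-1,6-dione with C7=C11 ester, via primary ozonide 29 (not isolated), via secondary ozonide 30 (not isolated)
Conditions: O3 (1 equiv, Sudan Red 7B end point), NaHCO3, CH2Cl2, −78 °C; Me2S, −78 °C to rt
Reagents that add atoms: ozone, [O-][O+]=O
Why: Ozone adds across the electron-rich C1=C6 bond in a concerted [3+2] cycloaddition to primary ozonide 29, which cycloreverts to a tethered ketone and carbonyl oxide that recombine to secondary ozonide 30, and dimethyl sulfide then reduces the O–O bond and releases both ketones. The closest known reaction type is the ozonolysis of bicyclo[4.4.0]dec-1(6)-enes (9,10-octalins) to cyclodecane-1,6-diones. No ring is closed by bond formation: the ten-membered ring is the periphery of rings A and B and appears by scission of their shared C1–C6 bond, so no macrocyclisation penalty is paid. No stereocentre is created, and C3, C4, C5, C8 and C10 are carried over unchanged from the rigid bicycle. The step needs chemoselectivity for C1=C6 over three other C=C bonds, which the substrate secures because C7=C11 and the side-chain alkene are α,β-unsaturated esters with allylic acyloxy groups while C1=C6 carries no carbonyl group, and one equivalent of ozone with a dye end point guards against over-oxidation. The C6 ketone emerges conjugated to the C7=C11 ester and is reduced at once in step 20 to forestall transannular aldol reaction of the 1,6-dione.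

Step 20
Reactants: 31 cyclodecane-1,6-dione with C7=C11 ester
Product: 33 3-O-TBS butenolide, via hydroxy ester 32 (not isolated)
Conditions: NaBH4, CeCl3·7H2O, MeOH/CH2Cl2, −78 °C; AcOH
Reagents that add atoms: none
Why: Luche reduction adds hydride 1,2 to the doubly activated C6 enone carbonyl in preference to the saturated, α-branched C1 ketone, hydride being expected anti to the epoxide C5–O bond (Felkin/chelation model for α,β-epoxy ketones) to give the 6S carbinol, whose alkoxide lactonises onto the cis C12 methyl ester.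

Step 21
Reactants: 33 3-O-TBS butenolide
Product: 34 target, (3S,4R,5S,6S,8S,10S)-13-acetoxy-8-[(Z)-4-acetoxy-3-methylbut-2-enoyloxy]-4,5-epoxy-3-hydroxy-1-oxogermacr-7(11)-en-12,6-olide
Conditions: HF·pyridine, pyridine, THF, 0 °C
Reagents that add atoms: none
Why: Fluoride-mediated desilylation under pyridine buffering cleaves the Si–O bond without opening the epoxide or dehydrating the β-hydroxy ketone.

Compound list
1 | 3-methylglutaric anhydride | CC1CC(=O)OC(=O)C1 | starting material
2 | (S)-5-methoxy-3-methyl-5-oxopentanoic acid | OC(=O)C[C@H](C)CC(=O)OC | intermediate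
3 | methyl (S)-5-(imidazol-1-yl)-3-methyl-5-oxopentanoate | COC(=O)C[C@@H](C)CC(=O)n1ccnc1 | intermediate (not isolated)
4 | dimethyl (5S)-5-methyl-3-oxoheptanedioate | COC(=O)CC(=O)C[C@H](C)CC(=O)OC | intermediate
5 | methyl bromopyruvate | COC(=O)C(=O)CBr | starting material
6 | dimethyl 4-hydroxy-2-[(2S)-4-methoxy-2-methyl-4-oxobutyl]-4,5-dihydrofuran-3,4-dicarboxylate (carbinol epimers) | COC(=O)C[C@@H](C)CC1=C(C(=O)OC)C(O)(C(=O)OC)CO1 | intermediate (not isolated)
7 | dimethyl 2-[(2S)-4-methoxy-2-methyl-4-oxobutyl]furan-3,4-dicarboxylate | COC(=O)C[C@@H](C)Cc1occ(C(=O)OC)c1C(=O)OC | intermediate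
8 | dimethyl (6S)-6-methyl-4-oxo-4,5,6,7-tetrahydro-1-benzofuran-3,5-dicarboxylate (C1 epimers) | C[C@H]1Cc2occ(C(=O)OC)c2C(=O)C1C(=O)OC | intermediate
9 | 2-bromo-N-methoxy-N-methylacetamide | CON(C)C(=O)CBr | starting material
10 | dimethyl (6S)-5-{2-[methoxy(methyl)amino]-2-oxoethyl}-6-methyl-4-oxo-4,5,6,7-tetrahydro-1-benzofuran-3,5-dicarboxylate (quaternary C1 not defined) | C[C@H]1Cc2occ(C(=O)OC)c2C(=O)C1(CC(=O)N(C)OC)C(=O)OC | intermediate
11 | methyl (6S)-5-{2-[methoxy(methyl)amino]-2-oxoethyl}-6-methyl-4-oxo-4,5,6,7-tetrahydro-1-benzofuran-3-carboxylate (C1 epimers) | C[C@H]1Cc2occ(C(=O)OC)c2C(=O)C1CC(=O)N(C)OC | intermediate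
12 | methyl (6S)-5-{2-[methoxy(methyl)amino]-2-oxoethyl}-6-methyl-4-(trifluoromethanesulfonyloxy)-6,7-dihydro-1-benzofuran-3-carboxylate | C[C@H]1Cc2occ(C(=O)OC)c2C(OS(=O)(=O)C(F)(F)F)=C1CC(=O)N(C)OC | intermediate
13 | methyl (6S)-6-methyl-5-(3-methyl-2-oxobut-3-enyl)-4-(trifluoromethanesulfonyloxy)-6,7-dihydro-1-benzofuran-3-carboxylate | C[C@H]1Cc2occ(C(=O)OC)c2C(OS(=O)(=O)C(F)(F)F)=C1CC(=O)C(C)=C | intermediate
14 | methyl (6S)-5-[(2S)-2-hydroxy-3-methylbut-3-enyl]-6-methyl-4-(trifluoromethanesulfonyloxy)-6,7-dihydro-1-benzofuran-3-carboxylate | C[C@H]1Cc2occ(C(=O)OC)c2C(OS(=O)(=O)C(F)(F)F)=C1C[C@H](O)C(C)=C | intermediate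
15 | TBS ether of 14 (3S) | C[C@H]1Cc2occ(C(=O)OC)c2C(OS(=O)(=O)C(F)(F)F)=C1C[C@H](O[Si](C)(C)C(C)(C)C)C(C)=C | intermediate
16 | furan endoperoxide of 15 (O2 bridging C8 and C13; epimers) | COC(=O)C1=C2C(OS(=O)(=O)C(F)(F)F)=C(C[C@H](O[Si](C)(C)C(C)(C)C)C(C)=C)[C@@H](C)CC23OOC1O3 | intermediate (not isolated)
17 | Z-enedione (C8 ketone, C13 aldehyde cis to C8, CO2Me cis to C6) | COC(=O)/C(C=O)=C1/C(=O)C[C@H](C)C(C[C@H](O[Si](C)(C)C(C)(C)C)C(C)=C)=C1OS(=O)(=O)C(F)(F)F | intermediate (not isolated)
18 | diol enol triflate (3S,8R,10S; 8-OH cis to 10-Me; C13H2OH cis to C8) | COC(=O)/C(CO)=C1/[C@H](O)C[C@H](C)C(C[C@H](O[Si](C)(C)C(C)(C)C)C(C)=C)=C1OS(=O)(=O)C(F)(F)F | intermediate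
19 | vinyl diene diol (3S,8R,10S) | COC(=O)/C(CO)=C1/[C@H](O)C[C@H](C)C(C[C@H](O[Si](C)(C)C(C)(C)C)C(C)=C)=C1C=C | intermediate
20 | 4-methylfuran-2(5H)-one | CC1=CC(=O)OC1 | starting material
21 | sodium (Z)-4-hydroxy-3-methylbut-2-enoate | [Na+].[O-]C(=O)/C=C(/C)CO | intermediate (not isolated)
22 | 4-methoxybenzyl (Z)-4-hydroxy-3-methylbut-2-enoate | COc1ccc(COC(=O)/C=C(/C)CO)cc1 | intermediate (not isolated)
23 | 4-methoxybenzyl (Z)-4-acetoxy-3-methylbut-2-enoate | COc1ccc(COC(=O)/C=C(/C)COC(C)=O)cc1 | intermediate
24 | (Z)-4-acetoxy-3-methylbut-2-enoic acid | OC(=O)/C=C(/C)COC(C)=O | intermediate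
25 | C13 monoacetate (3S,8R,10S; 8-OH free) | COC(=O)/C(COC(C)=O)=C1/[C@H](O)C[C@H](C)C(C[C@H](O[Si](C)(C)C(C)(C)C)C(C)=C)=C1C=C | intermediate
26 | C8 ester (3S,8S,10S; 8-acyloxy trans to 10-Me) | COC(=O)/C(COC(C)=O)=C1/[C@@H](OC(=O)/C=C(/C)COC(C)=O)C[C@H](C)C(C[C@H](O[Si](C)(C)C(C)(C)C)C(C)=C)=C1C=C | intermediate
27 | octalin diene (C4=C5 and C1=C6; 3-OTBS and 10-Me on one face, 8-acyloxy on the other) | COC(=O)/C(COC(C)=O)=C1/[C@@H](OC(=O)/C=C(/C)COC(C)=O)C[C@H](C)C2=C1C=C(C)[C@@H](O[Si](C)(C)C(C)(C)C)C2 | intermediate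
28 | epoxy octalin with C7 alkylidene ester (4,5-epoxide anti to 3-OTBS; CO2Me cis to C6) | COC(=O)/C(COC(C)=O)=C1/[C@@H](OC(=O)/C=C(/C)COC(C)=O)C[C@H](C)C2=C1[C@@H]3O[C@]3(C)[C@@H](O[Si](C)(C)C(C)(C)C)C2 | intermediate
29 | primary ozonide (1,2,3-trioxolane across C1–C6) | COC(=O)/C(COC(C)=O)=C1/[C@@H](OC(=O)/C=C(/C)COC(C)=O)C[C@H](C)C25OOOC15[C@@H]3O[C@]3(C)[C@@H](O[Si](C)(C)C(C)(C)C)C2 | intermediate (not isolated)
30 | secondary ozonide (1,2,4-trioxolane bridging C1 and C6) | COC(=O)/C(COC(C)=O)=C1/[C@@H](OC(=O)/C=C(/C)COC(C)=O)C[C@H](C)C25OOC1(O5)[C@@H]3O[C@]3(C)[C@@H](O[Si](C)(C)C(C)(C)C)C2 | intermediate (not isolated)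
31 | cyclodecane-1,6-dione with C7=C11 ester (3-OTBS, 4,5-epoxide, 8-acyloxy, 10-Me) | COC(=O)/C(COC(C)=O)=C1/[C@@H](OC(=O)/C=C(/C)COC(C)=O)C[C@H](C)C(=O)C[C@H](O[Si](C)(C)C(C)(C)C)[C@@]2(C)O[C@H]2C1=O | intermediate
32 | 6S hydroxy ester (C6–OH cis to the epoxide oxygen) | COC(=O)/C(COC(C)=O)=C1/[C@@H](OC(=O)/C=C(/C)COC(C)=O)C[C@H](C)C(=O)C[C@H](O[Si](C)(C)C(C)(C)C)[C@@]2(C)O[C@H]2[C@H]1O | intermediate (not isolated)
33 | 3-O-TBS ether of the target | CC(=O)OCC1=C2[C@@H](OC(=O)/C=C(/C)COC(C)=O)C[C@H](C)C(=O)C[C@H](O[Si](C)(C)C(C)(C)C)[C@@]3(C)O[C@H]3[C@H]2OC1=O | intermediate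
34 | (3S,4R,5S,6S,8S,10S)-13-acetoxy-8-[(Z)-4-acetoxy-3-methylbut-2-enoyloxy]-4,5-epoxy-3-hydroxy-1-oxogermacr-7(11)-en-12,6-olide | CC(=O)OCC1=C2[C@@H](OC(=O)/C=C(/C)COC(C)=O)C[C@H](C)C(=O)C[C@H](O)[C@@]3(C)O[C@H]3[C@H]2OC1=O | target

Total step count: 21. Longest linear sequence: 19 steps (steps 1–12 and 15–21; steps 13 and 14 prepare acid 24).

Steps most likely to fail

Step 18. The oxidant may attack the tetrasubstituted C1=C6 alkene in competition with C4=C5, or deliver oxygen syn to the silyl ether. The fallback sets out from 25 and comes back at 28. Ring-closing metathesis of 25 under the conditions of step 17 gives the C8-hydroxy octalin diene F1. Dess–Martin oxidation gives the cross-conjugated C8 ketone F2, in which C1=C6 is attached to an alkylidene β-keto ester and is electron-poor. mCPBA with NaHCO3 then epoxidises C4=C5 anti to the silyl ether to give the epoxy ketone F3. (R)-Me-CBS with catecholborane sets 8S under catalyst control in the epoxy alcohol F4. Yamaguchi esterification of F4 with acid 24 (2,4,6-trichlorobenzoyl chloride, Et3N, DMAP), which retains configuration, gives 28. This path also avoids the inverting esterification of step 16.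

Step 19. Ozone may not discriminate well enough between C1=C6 and the enoate alkenes, or the ozonide may fragment abnormally instead of giving both ketones. The fallback sets out from 28 and comes back at 31. Stoichiometric osmylation of C1=C6 with OsO4 and TMEDA in CH2Cl2 at −78 °C, followed by reductive work-up, gives the ring-fusion cis-diol F5. Pb(OAc)4 then cleaves the glycol to dione 31, so the medium ring is still released by cutting the shared bond.

Step 20. Hydride may add to the conformationally mobile C6 ketone with poor facial selectivity, or reduce the C1 ketone as well. The fallback sets out from 31 and comes back at 33. (S)-Me-CBS with catecholborane at −78 °C (alkenyl C7 as the large group) reduces the C6 carbonyl under catalyst control to hydroxy ester 32. Lactonisation to 33 is then done as a separate operation with PPTS in toluene. No new compound arises.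

Further compounds
F1 | step 18 | C8-hydroxy octalin diene (8R-OH, 3S-OTBS, C13 acetate) | COC(=O)/C(COC(C)=O)=C1/[C@H](O)C[C@H](C)C2=C1C=C(C)[C@@H](O[Si](C)(C)C(C)(C)C)C2
F2 | step 18 | C8 ketone of the octalin diene | COC(=O)/C(COC(C)=O)=C1/C(=O)C[C@H](C)C2=C1C=C(C)[C@@H](O[Si](C)(C)C(C)(C)C)C2
F3 | step 18 | 4,5-epoxy C8 ketone (epoxide anti to 3-OTBS) | COC(=O)/C(COC(C)=O)=C1/C(=O)C[C@H](C)C2=C1[C@@H]3O[C@]3(C)[C@@H](O[Si](C)(C)C(C)(C)C)C2
F4 | step 18 | 4,5-epoxy 8S alcohol | COC(=O)/C(COC(C)=O)=C1/[C@@H](O)C[C@H](C)C2=C1[C@@H]3O[C@]3(C)[C@@H](O[Si](C)(C)C(C)(C)C)C2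
F5 | step 19 | ring-fusion C1,C6 cis-diol of 28 | COC(=O)/C(COC(C)=O)=C1/[C@@H](OC(=O)/C=C(/C)COC(C)=O)C[C@H](C)C2(O)C1(O)[C@@H]3O[C@]3(C)[C@@H](O[Si](C)(C)C(C)(C)C)C2
F0 | step 20 | none | none
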